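**Plan**

Locants: ring C1 (O-angelate), C2 (OH), C3 (Me, OH), C4 (Cl), C6 (side chain); side chain C1′ (=CH2), C2′, C3′ (O-angelate), C4′, oxirane.
1. Cuts, in order: the two silyl-masked hydroxyls and the oxirane oxygen (late epoxidation of a prenyl alkene), the C3′ angelate, then the C2′–C3′ bond.
2. Enabling feature: CH2=C2′ lies between ring C6–H and the carbinol C3′–O, the retron of an alkenylchromium addition to an aldehyde. C2′ is the carbonyl carbon of the acetyl group left when carvone's isopropenyl is cleaved, so the enol triflate is one step away and carvone's methyl ends as the exocyclic methylene.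
3. Forward order: the cyclohexane is the ring of (S)-carvone and is never opened. It is oxygenated at C1/C2, epoxidised and chlorinated at C3/C4, silylated, and its isopropenyl is converted to the enol triflate; the chain is then joined with 4-methylpent-3-enal, acylated, epoxidised and desilylated.
4. Stereochemistry: C6 from carvone; C1 by anti hydroxylation then SN2 inversion; C2 by hydride delivery anti to the pseudo-axial acyloxy group; C3/C4 by hydroxyl-directed epoxidation and trans-diaxial chloride opening; C3′ by the chiral Cr(III)–sulfonamide complex; the oxirane carbon by a chiral dioxirane.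

Key step: step 10

Assumption: the facial sense of the two reagent-controlled steps (10 and 12) is taken from the accepted transition-state models; if either sense were opposite, the antipodal ligand or ketone would be used and the route would be unchanged.

**Route**

Step 1
Reactants: 1 (S)-(+)-carvone
Product: 3 (5R,6R)-6-hydroxy-2-methyl-5-(prop-1-en-2-yl)cyclohex-2-en-1-one (trans-6-hydroxycarvone), via sodium dienolate 2 (not isolated)
Conditions: NaHMDS, THF, −78 °C; then 2-(phenylsulfonyl)-3-phenyloxaziridine, −78 °C; AcOH quench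
Reagents that add atoms: 2-(phenylsulfonyl)-3-phenyloxaziridine, O=S(=O)(c1ccccc1)N1OC1c1ccccc1
Why: Kinetic α′-deprotonation gives the cross-conjugated dienolate, and electrophilic enolate hydroxylation by the N-sulfonyloxaziridine should occur on the face anti to the adjacent isopropenyl group, placing the new C6–OH trans to it.

Step 2
Reactants: 3 trans-6-hydroxycarvone; 4 angelic acid, (2Z)-2-methylbut-2-enoic acid
Product: 5 (1S,6R)-3-methyl-2-oxo-6-(prop-1-en-2-yl)cyclohex-3-en-1-yl (2Z)-2-methylbut-2-enoate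
Conditions: PPh3, DIAD, THF, 0 °C → rt
Reagents that add atoms: none
Why: Mitsunobu esterification of the carbonyl-activated secondary alcohol should proceed by SN2 with inversion, placing the angelate cis to the isopropenyl group under neutral conditions that do not isomerise the Z-enoate.

Step 3
Reactants: 5 cis-angeloyloxy enone
Product: 6 (1S,2R,6R)-2-hydroxy-3-methyl-6-(prop-1-en-2-yl)cyclohex-3-en-1-yl (2Z)-2-methylbut-2-enoate
Conditions: NaBH4, CeCl3·7H2O, MeOH, −78 °C; AcOH quench at −78 °C
Reagents that add atoms: none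
Why: Luche 1,2-reduction, in which hydride should add anti to the pseudo-axial α-acyloxy group (the face away from both ring substituents), giving the allylic alcohol cis to the angelate and to the isopropenyl group.

Step 4
Reactants: 6 allylic alcohol
Product: 7 (1S,2S,3S,4R,6R)-2-hydroxy-1-methyl-4-(prop-1-en-2-yl)-7-oxabicyclo[4.1.0]heptan-3-yl (2Z)-2-methylbut-2-enoate (epoxide O, OH, angelate and isopropenyl all on one ring face)
Conditions: VO(acac)2 (cat.), t-BuOOH, CH2Cl2, 0 °C → rt
Reagents that add atoms: tert-butyl hydroperoxide, CC(C)(C)OO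
Why: Vanadium-catalysed hydroxyl-directed epoxidation delivers oxygen syn to the allylic OH and only to the ring alkene, since the isopropenyl and angelate alkenes lack a directing allylic hydroxyl.

Step 5
Reactants: 7 epoxy alcohol
Product: 8 (1S,2S,3S,4S,6R)-4-chloro-2,3-dihydroxy-3-methyl-6-(prop-1-en-2-yl)cyclohexyl (2Z)-2-methylbut-2-enoate
Conditions: LiCl, AcOH, THF, rt
Reagents that add atoms: lithium chloride, [Li+].[Cl-]
Why: Acid-assisted SN2 opening by chloride at the secondary epoxide carbon from the unencumbered face is the trans-diaxial (Fürst–Plattner) mode of the half-chair with the C6 substituent equatorial, and is also favoured sterically and by the inductive deactivation of the tertiary carbon next to C2–O, giving Cl trans to the retained tertiary OH.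

Step 6
Reactants: 8 chlorodiol
Product: 9 (1S,2S,3S,4S,6R)-4-chloro-3-methyl-6-(prop-1-en-2-yl)-2,3-bis[(triethylsilyl)oxy]cyclohexyl (2Z)-2-methylbut-2-enoate
Conditions: TESOTf (excess), 2,6-lutidine, CH2Cl2, −78 → 0 °C
Reagents that add atoms: triethylsilyl trifluoromethanesulfonate, CC[Si](CC)(CC)OS(=O)(=O)C(F)(F)F
Why: Silyl triflate silylation caps the secondary and the hindered tertiary hydroxyl, so that no alkoxide trans to chloride can form later (no epoxide re-closure) and C2–OH is kept out of the later acylation.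

Step 7
Reactants: 9 bis-silyl ether
Product: 11 (1S,2S,3S,4S,6S)-6-acetyl-4-chloro-3-methyl-2,3-bis[(triethylsilyl)oxy]cyclohexyl (2Z)-2-methylbut-2-enoate, via vicinal diol 10 (not isolated)
Conditions: OsO4 (cat.), NaIO4, 2,6-lutidine, 1,4-dioxane/H2O, rt
Reagents that add atoms: osmium tetroxide, O=[Os](=O)(=O)=O; sodium periodate (terminal oxygen source), [Na+].[O-]I(=O)(=O)=O
Why: Lemieux–Johnson cleavage, in which the electron-rich 1,1-disubstituted alkene should be dihydroxylated much faster than the conjugated Z-trisubstituted angelate, and the buffered, non-basic medium leaves the β-acyloxy ketone and its α-stereocentre untouched.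

Step 8
Reactants: 11 methyl ketone
Product: 13 (1S,2S,3S,4S,6S)-4-chloro-3-methyl-2,3-bis[(triethylsilyl)oxy]-6-{1-[(trifluoromethanesulfonyl)oxy]ethenyl}cyclohexyl (2Z)-2-methylbut-2-enoate, via potassium enolate 12 (not isolated)
Conditions: KHMDS, THF, −78 °C (ketone added to base); then N-(5-chloropyridin-2-yl)triflimide, −78 °C
Reagents that add atoms: N-(5-chloropyridin-2-yl)bis(trifluoromethanesulfonyl)imide, O=S(=O)(N(c1ccc(Cl)cn1)S(=O)(=O)C(F)(F)F)C(F)(F)F
Why: Kinetic deprotonation by the hindered amide base at the methyl group (not at the ring methine, whose enolate could expel the β-angelate) and O-triflation at low temperature give the terminal enol triflate with C6 unchanged.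

Step 9
Reactants: 14 4-methylpent-3-en-1-ol
Product: 15 4-methylpent-3-enal
Conditions: Dess–Martin periodinane, pyridine, CH2Cl2, 0 °C; filtered and used at once as a solution
Reagents that add atoms: none
Why: Dess–Martin oxidation under buffered, near-neutral conditions gives the β,γ-unsaturated aldehyde without migration of the alkene into conjugation.

Step 10
Reactants: 13 enol triflate; 15 4-methylpent-3-enal
Product: 16 (1S,2S,3S,4S,6R)-4-chloro-6-[(3S)-3-hydroxy-6-methylhepta-1,5-dien-2-yl]-3-methyl-2,3-bis[(triethylsilyl)oxy]cyclohexyl (2Z)-2-methylbut-2-enoate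
Conditions: CrCl2, N-{2-[(4R)-4-isopropyl-4,5-dihydro-1,3-oxazol-2-yl]-6-methylphenyl}methanesulfonamide, Et3N, THF, rt; then NiCl2 (cat.), 13, 15, rt; aqueous serinate work-up
Reagents that add atoms: none
Why: Ni(0) inserts into the C(sp2)–OTf bond of 13, the alkenyl group is passed to Cr(III), and the alkenylchromium adds to the aldehyde inside the coordination sphere of the chiral sulfonamide–chromium complex (Nozaki–Hiyama–Kishi reaction). The closest known reaction type is the ligand-controlled Ni/Cr coupling of 2-halo- or 2-triflyloxy-alk-1-enes with aldehydes to give 2-substituted allylic alcohols. No ring is closed. The new carbinol centre C3′ is set by the ligand, which should direct the alkenyl group to the Re face of 15 and so give the (3S) alcohol; the neighbouring ring stereocentre C6 is the only competing control element. The step needs chemoselectivity for the aldehyde over the angelate ester, the secondary chloride and the silyl ethers, which the non-basic, carbonyl-selective alkenylchromium secures, and the same mildness keeps the β,γ-alkene of 15 out of conjugation.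

Step 11
Reactants: 16 allylic alcohol; 4 angelic acid
Product: 17 (1S,2S,3S,4S,6R)-4-chloro-3-methyl-6-{(3S)-6-methyl-3-[(2Z)-2-methylbut-2-enoyloxy]hepta-1,5-dien-2-yl}-2,3-bis[(triethylsilyl)oxy]cyclohexyl (2Z)-2-methylbut-2-enoate
Conditions: 4, 2,4,6-trichlorobenzoyl chloride, Et3N, toluene, rt; then 16, toluene, 75 °C (no DMAP)
Reagents that add atoms: none
Why: Yamaguchi-type mixed-anhydride esterification acylates the only free hydroxyl with retention at C3′, and omitting the nucleophilic catalyst avoids the addition–elimination path that turns angelate into tiglate.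

Step 12
Reactants: 17 bis-angelate
Product: 18 (1S,2S,3S,4S,6R)-4-chloro-6-{(3S)-4-[(2S)-3,3-dimethyloxiran-2-yl]-3-[(2Z)-2-methylbut-2-enoyloxy]but-1-en-2-yl}-3-methyl-2,3-bis[(triethylsilyl)oxy]cyclohexyl (2Z)-2-methylbut-2-enoate
Conditions: 1,2:4,5-di-O-isopropylidene-β-L-erythro-2,3-hexodiulo-2,6-pyranose (L-configured epoxidation ketone), Oxone, K2CO3, Bu4NHSO4, MeCN/CH2(OMe)2/aq. borate buffer, 0 °C
Reagents that add atoms: potassium peroxymonosulfate (active component of Oxone; oxygen passed on through the dioxirane of the ketone), [K+].[O-]S(=O)(=O)OO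
Why: Shi epoxidation, in which the electrophilic chiral dioxirane should pick the only electron-rich trisubstituted alkene (the 1,1-disubstituted alkene carries an allylic ester and the angelates are conjugated) and, through the spiro transition state of the L-configured ketone, give the (S)-oxirane; with both ring hydroxyls silylated the buffered base cannot close the chlorohydrin to an epoxide.

Step 13
Reactants: 18 bis-silyl ether
Product: 19 the target, (1S,2S,3S,4S,6R)-4-chloro-6-{(3S)-4-[(2S)-3,3-dimethyloxiran-2-yl]-3-[(2Z)-2-methylbut-2-enoyloxy]but-1-en-2-yl}-2,3-dihydroxy-3-methylcyclohexyl (2Z)-2-methylbut-2-enoate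
Conditions: HF·pyridine, excess pyridine, THF, 0 °C → rt
Reagents that add atoms: none
Why: Buffered fluoride-mediated Si–O cleavage removes both triethylsilyl ethers without generating a free alkoxide, so chloride displacement and 1,2-acyl migration are not triggered, and a trisubstituted oxirane is known to tolerate pyridine-buffered HF·pyridine.

**Compound list**

1 | (S)-(+)-carvone, (5S)-2-methyl-5-(prop-1-en-2-yl)cyclohex-2-en-1-one | C=C(C)[C@H]1CC=C(C)C(=O)C1 | starting material
2 | sodium (3S)-6-methyl-3-(prop-1-en-2-yl)cyclohexa-1,5-dien-1-olate | C=C(C)[C@H]1CC=C(C)C([O-])=C1.[Na+] | intermediate (not isolated)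
3 | (5R,6R)-6-hydroxy-2-methyl-5-(prop-1-en-2-yl)cyclohex-2-en-1-one | C=C(C)[C@H]1CC=C(C)C(=O)[C@@H]1O | intermediate
4 | angelic acid, (2Z)-2-methylbut-2-enoic acid | C/C=C(/C)C(=O)O | starting material
5 | (1S,6R)-3-methyl-2-oxo-6-(prop-1-en-2-yl)cyclohex-3-en-1-yl (2Z)-2-methylbut-2-enoate | C=C(C)[C@H]1CC=C(C)C(=O)[C@H]1OC(=O)/C(C)=C\C | intermediate
6 | (1S,2R,6R)-2-hydroxy-3-methyl-6-(prop-1-en-2-yl)cyclohex-3-en-1-yl (2Z)-2-methylbut-2-enoate | C=C(C)[C@H]1CC=C(C)[C@@H](O)[C@H]1OC(=O)/C(C)=C\C | intermediate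
7 | (1S,2S,3S,4R,6R)-2-hydroxy-1-methyl-4-(prop-1-en-2-yl)-7-oxabicyclo[4.1.0]heptan-3-yl (2Z)-2-methylbut-2-enoate | C=C(C)[C@H]1C[C@H]2O[C@@]2(C)[C@@H](O)[C@H]1OC(=O)/C(C)=C\C | intermediate
8 | (1S,2S,3S,4S,6R)-4-chloro-2,3-dihydroxy-3-methyl-6-(prop-1-en-2-yl)cyclohexyl (2Z)-2-methylbut-2-enoate | C=C(C)[C@H]1C[C@H](Cl)[C@@](C)(O)[C@@H](O)[C@H]1OC(=O)/C(C)=C\C | intermediate
9 | (1S,2S,3S,4S,6R)-4-chloro-3-methyl-6-(prop-1-en-2-yl)-2,3-bis[(triethylsilyl)oxy]cyclohexyl (2Z)-2-methylbut-2-enoate | C=C(C)[C@H]1C[C@H](Cl)[C@@](C)(O[Si](CC)(CC)CC)[C@@H](O[Si](CC)(CC)CC)[C@H]1OC(=O)/C(C)=C\C | intermediate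
10 | (1S,2S,3S,4S,6S)-4-chloro-6-(1,2-dihydroxypropan-2-yl)-3-methyl-2,3-bis[(triethylsilyl)oxy]cyclohexyl (2Z)-2-methylbut-2-enoate (either configuration at the new carbinol carbon) | CC(O)(CO)[C@H]1C[C@H](Cl)[C@@](C)(O[Si](CC)(CC)CC)[C@@H](O[Si](CC)(CC)CC)[C@H]1OC(=O)/C(C)=C\C | intermediate (not isolated)
11 | (1S,2S,3S,4S,6S)-6-acetyl-4-chloro-3-methyl-2,3-bis[(triethylsilyl)oxy]cyclohexyl (2Z)-2-methylbut-2-enoate | CC(=O)[C@H]1C[C@H](Cl)[C@@](C)(O[Si](CC)(CC)CC)[C@@H](O[Si](CC)(CC)CC)[C@H]1OC(=O)/C(C)=C\C | intermediate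
12 | terminal potassium enolate of 11 (CH2=C(OK)– on ring C6) | C=C([O-])[C@H]1C[C@H](Cl)[C@@](C)(O[Si](CC)(CC)CC)[C@@H](O[Si](CC)(CC)CC)[C@H]1OC(=O)/C(C)=C\C.[K+] | intermediate (not isolated)
13 | (1S,2S,3S,4S,6S)-4-chloro-3-methyl-2,3-bis[(triethylsilyl)oxy]-6-{1-[(trifluoromethanesulfonyl)oxy]ethenyl}cyclohexyl (2Z)-2-methylbut-2-enoate | C=C(OS(=O)(=O)C(F)(F)F)[C@H]1C[C@H](Cl)[C@@](C)(O[Si](CC)(CC)CC)[C@@H](O[Si](CC)(CC)CC)[C@H]1OC(=O)/C(C)=C\C | intermediate
14 | 4-methylpent-3-en-1-ol | CC(C)=CCCO | starting material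
15 | 4-methylpent-3-enal | CC(C)=CCC=O | intermediate
16 | (1S,2S,3S,4S,6R)-4-chloro-6-[(3S)-3-hydroxy-6-methylhepta-1,5-dien-2-yl]-3-methyl-2,3-bis[(triethylsilyl)oxy]cyclohexyl (2Z)-2-methylbut-2-enoate | C=C([C@H](CC=C(C)C)O)[C@H]1C[C@H](Cl)[C@@](C)(O[Si](CC)(CC)CC)[C@@H](O[Si](CC)(CC)CC)[C@H]1OC(=O)/C(C)=C\C | intermediate
17 | (1S,2S,3S,4S,6R)-4-chloro-3-methyl-6-{(3S)-6-methyl-3-[(2Z)-2-methylbut-2-enoyloxy]hepta-1,5-dien-2-yl}-2,3-bis[(triethylsilyl)oxy]cyclohexyl (2Z)-2-methylbut-2-enoate | C=C([C@H](CC=C(C)C)OC(=O)/C(C)=C\C)[C@H]1C[C@H](Cl)[C@@](C)(O[Si](CC)(CC)CC)[C@@H](O[Si](CC)(CC)CC)[C@H]1OC(=O)/C(C)=C\C | intermediate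
18 | (1S,2S,3S,4S,6R)-4-chloro-6-{(3S)-4-[(2S)-3,3-dimethyloxiran-2-yl]-3-[(2Z)-2-methylbut-2-enoyloxy]but-1-en-2-yl}-3-methyl-2,3-bis[(triethylsilyl)oxy]cyclohexyl (2Z)-2-methylbut-2-enoate | C=C([C@H](C[C@@H]1OC1(C)C)OC(=O)/C(C)=C\C)[C@H]1C[C@H](Cl)[C@@](C)(O[Si](CC)(CC)CC)[C@@H](O[Si](CC)(CC)CC)[C@H]1OC(=O)/C(C)=C\C | intermediate
19 | (1S,2S,3S,4S,6R)-4-chloro-6-{(3S)-4-[(2S)-3,3-dimethyloxiran-2-yl]-3-[(2Z)-2-methylbut-2-enoyloxy]but-1-en-2-yl}-2,3-dihydroxy-3-methylcyclohexyl (2Z)-2-methylbut-2-enoate | C=C([C@H](C[C@@H]1OC1(C)C)OC(=O)/C(C)=C\C)[C@H]1C[C@H](Cl)[C@@](C)(O)[C@@H](O)[C@H]1OC(=O)/C(C)=C\C | target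

**Step count and risks**

Total step count: 13. Longest linear sequence: 12 steps (from 1: steps 1–8 and 10–13).

Steps most likely to fail:

Step 10. The ligand-controlled facial selectivity may be eroded by the adjacent ring stereocentre C6, or oxidative addition at the hindered enol triflate may be slow. Fallback: the coupling is run from 13 and 15 without the chiral ligand (CrCl2, cat. NiCl2, DMSO) and the two carbinol epimers are separated. Compound 16 continues through step 11. Its C3′ epimer, (1S,2S,3S,4S,6R)-4-chloro-6-[(3R)-3-hydroxy-6-methylhepta-1,5-dien-2-yl]-3-methyl-2,3-bis[(triethylsilyl)oxy]cyclohexyl (2Z)-2-methylbut-2-enoate F1, is esterified with angelic acid 4 under Mitsunobu conditions (PPh3, DIAD, THF) with inversion. Both epimers thus converge on the same ester; the fallback sets out from 13 and comes back to the route at 17.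

Step 8. The kinetic methyl enolate may equilibrate to the ring-side enolate, which would expel the β-angelate (E1cB) or epimerise C6. Fallback without any enolate: from 11, condensation with 1,2-bis(tert-butyldimethylsilyl)hydrazine (cat. Sc(OTf)3, CH2Cl2) gives the N-silyl hydrazone, (1S,2S,3S,4S,6R)-6-{1-[2-(tert-butyldimethylsilyl)hydrazinylidene]ethyl}-4-chloro-3-methyl-2,3-bis[(triethylsilyl)oxy]cyclohexyl (2Z)-2-methylbut-2-enoate F2. Iodine and 1,1,3,3-tetramethylguanidine in THF at 0 °C (Barton vinyl iodide synthesis) then give (1S,2S,3S,4S,6S)-4-chloro-6-(1-iodoethenyl)-3-methyl-2,3-bis[(triethylsilyl)oxy]cyclohexyl (2Z)-2-methylbut-2-enoate F3. This iodide takes the place of 13 under the conditions of step 10, and the route is rejoined at 16.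

Step 2. The activated α-oxyphosphonium may eliminate towards the cross-conjugated dienone (and on to the phenol), or stereochemical integrity may be lost by enolisation of the α-acyloxy ketone. Fallback: from 3, mesylation (MsCl, Et3N, CH2Cl2, −20 °C) gives (1R,6R)-3-methyl-2-oxo-6-(prop-1-en-2-yl)cyclohex-3-en-1-yl methanesulfonate F4. Displacement with caesium angelate (from 4 and Cs2CO3, DMF, rt) should then occur with inversion at the carbonyl-activated carbon and return to the route at 5.

Further compounds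
F1 | step 10 | (1S,2S,3S,4S,6R)-4-chloro-6-[(3R)-3-hydroxy-6-methylhepta-1,5-dien-2-yl]-3-methyl-2,3-bis[(triethylsilyl)oxy]cyclohexyl (2Z)-2-methylbut-2-enoate | C=C([C@@H](CC=C(C)C)O)[C@H]1C[C@H](Cl)[C@@](C)(O[Si](CC)(CC)CC)[C@@H](O[Si](CC)(CC)CC)[C@H]1OC(=O)/C(C)=C\C
F2 | step 8 | (1S,2S,3S,4S,6R)-6-{1-[2-(tert-butyldimethylsilyl)hydrazinylidene]ethyl}-4-chloro-3-methyl-2,3-bis[(triethylsilyl)oxy]cyclohexyl (2Z)-2-methylbut-2-enoate | CC(=NN[Si](C)(C)C(C)(C)C)[C@H]1C[C@H](Cl)[C@@](C)(O[Si](CC)(CC)CC)[C@@H](O[Si](CC)(CC)CC)[C@H]1OC(=O)/C(C)=C\C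
F3 | step 8 | (1S,2S,3S,4S,6S)-4-chloro-6-(1-iodoethenyl)-3-methyl-2,3-bis[(triethylsilyl)oxy]cyclohexyl (2Z)-2-methylbut-2-enoate | C=C(I)[C@H]1C[C@H](Cl)[C@@](C)(O[Si](CC)(CC)CC)[C@@H](O[Si](CC)(CC)CC)[C@H]1OC(=O)/C(C)=C\C
F4 | step 2 | (1R,6R)-3-methyl-2-oxo-6-(prop-1-en-2-yl)cyclohex-3-en-1-yl methanesulfonate | C=C(C)[C@H]1CC=C(C)C(=O)[C@@H]1OS(C)(=O)=O
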